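The trans-decalin is disconnected at C4a–C8a and C5–C6. One intramolecular Diels–Alder reaction of an acyclic (R)-trienal then closes ring A (the ether ring) and ring B (the carbinol ring) together and sets C4a and C8a. The step exploits the quaternary angular carbon C4a, bonded to the ring-fusion CH (C8a), and the tertiary ether carbon C2, the only stereocentre able to sit in a diene–dienophile tether and relay its configuration. The precursor is a 2-alkylacrolein linked through a CH2CH2C(CH3)(OSiEt3)CH2 tether to an (E)-diene that carries the silylated hydroxyisopropyl group. The biaryl ether is attached afterwards by iodonium O-arylation and two cross-couplings.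

Key step: step 9

Remark: decalin locants throughout follow naphthalene numbering (C2 = ether/carbinol carbon, C4a = angular carbon, C7 = carbon bearing the oxygenated propan-2-yl group, C8a = ring-fusion CH; ring A = C1–C4, C4a, C8a; ring B = C5–C8, C4a, C8a), and the aldehyde is unveiled by oxidation instead of acetal hydrolysis because the tertiary and dienylic silyl ethers would not survive aqueous acid.

Step 1
Reactants: 1 (R)-2-methylglycidol
Product: 2 (S)-2-methylpent-4-ene-1,2-diol
Conditions: CH2=CHMgBr (3 equiv), CuI (10 mol%), THF, −30 → 0 °C; aq. NH4Cl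
Reagents that add atoms: vinylmagnesium bromide, C=C[Mg]Br
Why: Copper-catalysed Grignard opening (SN2) of the epoxide at its unhindered CH2 terminus; the quaternary stereocentre is not touched and keeps its configuration, its descriptor changing only through the priority rules.

Step 2
Reactants: 2 (S)-2-methylpent-4-ene-1,2-diol
Product: 3 (S)-2-hydroxy-2-methylpent-4-en-1-yl 4-methylbenzenesulfonate
Conditions: TsCl (1.05 equiv), Et3N (1.5 equiv), Bu2SnO (2 mol%), CH2Cl2, 0 °C → rt
Reagents that add atoms: 4-toluenesulfonyl chloride, Cc1ccc(cc1)S(=O)(=O)Cl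
Why: Tin-acetal-catalysed sulfonylation selects the primary hydroxyl of the 1,2-diol, the tertiary one being too hindered to react.

Step 3
Reactants: 3 (S)-2-hydroxy-2-methylpent-4-en-1-yl 4-methylbenzenesulfonate
Product: 5 (R)-5-methyloct-7-ene-1,5-diol, via epoxide 4 (not isolated)
Conditions: NaH (1.1 equiv), THF, 0 °C → rt; solution added to ClMg(CH2)3OMgCl (2.5 equiv, from 3-chloropropan-1-ol, i-PrMgCl, then Mg, THF), CuI (10 mol%), −30 → 0 °C; aq. NH4Cl
Reagents that add atoms: chloromagnesium 3-(chloromagnesio)propan-1-olate, Cl[Mg]CCCO[Mg]Cl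
Why: Intramolecular Williamson etherification gives the volatile epoxide 4, kept in solution, and copper-catalysed Grignard opening at its CH2 terminus adds the three-carbon alkoxide arm without touching the stereocentre.

Step 4
Reactants: 5 (R)-5-methyloct-7-ene-1,5-diol
Product: 6 (R)-5-methyl-1,5-bis(triethylsilyloxy)oct-7-ene
Conditions: TESOTf (2.5 equiv), 2,6-lutidine (4 equiv), CH2Cl2, −78 → 0 °C
Reagents that add atoms: triethylsilyl trifluoromethanesulfonate, CC[Si](CC)(CC)OS(=O)(=O)C(F)(F)F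
Why: Silylation with a silyl triflate and 2,6-lutidine is reactive enough for the tertiary homoallylic alcohol, so both hydroxyls are capped in one operation.

Step 5
Reactants: 7 2-methylbut-3-yn-2-ol
Product: 8 tert-butyldimethyl[(2-methylbut-3-yn-2-yl)oxy]silane
Conditions: TBSOTf (1.1 equiv), 2,6-lutidine (1.5 equiv), CH2Cl2, 0 °C → rt
Reagents that add atoms: tert-butyldimethylsilyl trifluoromethanesulfonate, CC(C)(C)[Si](C)(C)OS(=O)(=O)C(F)(F)F
Why: Silyl triflate silylation of a tertiary propargylic alcohol, to which the terminal alkyne is inert.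

Step 6
Reactants: 6 (R)-5-methyl-1,5-bis(triethylsilyloxy)oct-7-ene; 8 tert-butyldimethyl[(2-methylbut-3-yn-2-yl)oxy]silane
Product: 9 (5R,7E)-10-(tert-butyldimethylsilyloxy)-5,10-dimethyl-9-methylidene-1,5-bis(triethylsilyloxy)undec-7-ene
Conditions: 8 (2 equiv), second-generation Grubbs catalyst (H2IMes)(PCy3)Cl2Ru=CHPh (5 mol%), ethylene (1 atm), CH2Cl2, 40 °C
Reagents that add atoms: none
Why: Enyne cross-metathesis of a terminal alkyne with a terminal alkene gives the 2-substituted 1,3-diene, ethylene keeping the ruthenium methylidene active and letting the new disubstituted alkene settle as the less strained (E)-isomer, and 6 holds no second alkene that could close a ring.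

Step 7
Reactants: 9 (5R,7E)-10-(tert-butyldimethylsilyloxy)-5,10-dimethyl-9-methylidene-1,5-bis(triethylsilyloxy)undec-7-ene
Product: 10 (5R,7E)-10-(tert-butyldimethylsilyloxy)-5,10-dimethyl-9-methylidene-5-(triethylsilyloxy)undec-7-enal
Conditions: (COCl)2 (3 equiv), DMSO (6 equiv), CH2Cl2, −78 → −40 °C; Et3N (10 equiv), −78 → 0 °C
Reagents that add atoms: none
Why: Swern oxidation applied directly to the silyl ether: the chlorosulfonium reagent cleaves only the unhindered primary O–SiEt3 bond and the resulting alkoxysulfonium salt collapses to the aldehyde, so no acid is needed in the presence of the tertiary and dienylic silyl ethers.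

Step 8
Reactants: 10 (5R,7E)-10-(tert-butyldimethylsilyloxy)-5,10-dimethyl-9-methylidene-5-(triethylsilyloxy)undec-7-enal
Product: 12 (5R,7E)-10-(tert-butyldimethylsilyloxy)-5,10-dimethyl-2,9-dimethylidene-5-(triethylsilyloxy)undec-7-enal, via Mannich base 11 (not isolated)
Conditions: CH2=NMe2+ I− (3 equiv), Et3N (6 equiv), CH2Cl2, rt
Reagents that add atoms: N,N-dimethylmethyleneiminium iodide, C=[N+](C)C.[I-]
Why: Mannich reaction at the aldehyde α-carbon with the preformed iminium salt, then base-induced elimination of dimethylamine (α-methylenation of an aldehyde), under conditions to which silyl ethers and the diene are inert.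

Step 9
Reactants: 12 (5R,7E)-10-(tert-butyldimethylsilyloxy)-5,10-dimethyl-2,9-dimethylidene-5-(triethylsilyloxy)undec-7-enal
Product: 13 (2R,4aR,8aR)-7-[2-(tert-butyldimethylsilyloxy)propan-2-yl]-2-methyl-2-(triethylsilyloxy)-1,3,4,5,6,8a-hexahydronaphthalene-4a(2H)-carbaldehyde
Conditions: Me2AlCl (1.1 equiv), CH2Cl2, −78 → −30 °C; aq. NaHCO3, potassium sodium tartrate
Reagents that add atoms: none
Why: Concerted [4+2] cycloaddition, accelerated by aluminium coordination to the formyl oxygen; the closest known reaction type is the intramolecular Diels–Alder reaction of 1,7,9-decatrienals whose dienophile is a 2-alkylacrolein. Ring A closes through the new C4a–C8a bond with the four-carbon tether held as a chair, and ring B is the cyclohexene of the cycloadduct, completed by the new C5–C6 bond. C4a and C8a are set relative to each other in the transition state that has the formyl group endo and the tether anti on the (E)-diene, which gives the trans ring fusion and puts the formyl group on the angular carbon. Their absolute sense is relayed from C2, because the chair with the C2 methyl equatorial and the silyloxy group axial is lower in energy than the alternative (a methyl group costs more in an axial site than a silyloxy group). The step needs π-facial and endo selectivity, while regiochemistry is fixed by the tether; the fully substituted C2 also favours the folded, reactive conformer. The tertiary dienylic silyl ether is a weak Lewis base, so at low temperature the aluminium reagent should stay on the aldehyde.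

Step 10
Reactants: 13 (2R,4aR,8aR)-7-[2-(tert-butyldimethylsilyloxy)propan-2-yl]-2-methyl-2-(triethylsilyloxy)-1,3,4,5,6,8a-hexahydronaphthalene-4a(2H)-carbaldehyde
Product: 15 (2R,4aS,8aR)-7-[2-(tert-butyldimethylsilyloxy)propan-2-yl]-2,4a-dimethyl-2-(triethylsilyloxy)-1,2,3,4,4a,5,6,8a-octahydronaphthalene, via N-silylhydrazone 14 (not isolated)
Conditions: TBSNHNHTBS (1.2 equiv), Sc(OTf)3 (1 mol%), CH2Cl2, rt; evaporate; KOtBu (2 equiv), t-BuOH (10 equiv), DMSO, 23 °C
Reagents that add atoms: none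
Why: Wolff–Kishner reduction in its N-silylhydrazone form: Sc(OTf)3-catalysed condensation of the hindered aldehyde, then alkoxide-induced desilylation, tautomerisation and loss of N2 at room temperature turn the formyl group into the angular methyl group without harming the silyl ethers or moving the ring alkene.

Step 11
Reactants: 15 (2R,4aS,8aR)-7-[2-(tert-butyldimethylsilyloxy)propan-2-yl]-2,4a-dimethyl-2-(triethylsilyloxy)-1,2,3,4,4a,5,6,8a-octahydronaphthalene
Product: 16 (2R,4aS,8aR)-7-[2-(tert-butyldimethylsilyloxy)propan-2-yl]-2,4a-dimethyl-1,2,3,4,4a,5,6,8a-octahydronaphthalen-2-ol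
Conditions: TBAF (2 equiv), THF, rt → 45 °C
Reagents that add atoms: none
Why: Fluoride-mediated desilylation, selective because a triethylsilyl ether is cleaved far faster than a tert-butyldimethylsilyl ether in a comparable tertiary environment.

Step 12
Reactants: 16 (2R,4aS,8aR)-7-[2-(tert-butyldimethylsilyloxy)propan-2-yl]-2,4a-dimethyl-1,2,3,4,4a,5,6,8a-octahydronaphthalen-2-ol
Product: 17 (2R,4aS,7R,8aS)-7-[2-(tert-butyldimethylsilyloxy)propan-2-yl]-2,4a-dimethyldecahydronaphthalen-2-ol
Conditions: H2 (1 atm), [Ir(cod)(PCy3)(py)]PF6 (5 mol%), CH2Cl2, rt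
Reagents that add atoms: none
Why: Homogeneous hydrogenation with the cationic iridium catalyst: the axial angular methyl group shields the β face and the axial C2 hydroxyl on the α face can bind iridium (hydroxyl-directed hydrogenation), so hydrogen should add from the α face and leave the C7 side chain equatorial (7R).

Step 13
Reactants: 18 4-bromo-2-chloro-1-iodobenzene
Product: 20 (4-bromo-2-chlorophenyl)(2,4,6-trimethoxyphenyl)iodonium 4-methylbenzenesulfonate, via iodane 19 (not isolated)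
Conditions: mCPBA (1.1 equiv), TsOH·H2O (1.1 equiv), MeCN, 77 °C; then 1,3,5-trimethoxybenzene (1.1 equiv), 77 °C → rt; Et2O trituration
Reagents that add atoms: 1,3,5-trimethoxybenzene, COc1cc(OC)cc(OC)c1; 4-toluenesulfonic acid monohydrate, Cc1ccc(cc1)S(=O)(=O)O.O
Why: One-pot diaryliodonium synthesis: the peracid oxidises the aryl iodide to the trivalent iodine tosylate 19, which attacks the electron-rich arene by electrophilic aromatic substitution, and the substrate has no other oxidisable group.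

Step 14
Reactants: 17 (2R,4aS,7R,8aS)-7-[2-(tert-butyldimethylsilyloxy)propan-2-yl]-2,4a-dimethyldecahydronaphthalen-2-ol; 20 (4-bromo-2-chlorophenyl)(2,4,6-trimethoxyphenyl)iodonium 4-methylbenzenesulfonate
Product: 22 (2R,4aS,7R,8aS)-2-(4-bromo-2-chlorophenoxy)-7-[2-(tert-butyldimethylsilyloxy)propan-2-yl]-2,4a-dimethyldecahydronaphthalene, via sodium alkoxide 21 (not isolated)
Conditions: NaH (1.2 equiv), toluene/THF, 40 °C; then 20 (1.3 equiv), rt
Reagents that add atoms: none
Why: Metal-free O-arylation of a tertiary alkoxide with a diaryliodonium salt: ligand exchange on iodine and ligand coupling at the ipso carbon of the electron-poorer ortho-substituted aryl group, the trimethoxyphenyl group staying on iodine, and C2 keeps its configuration because its C–O bond is never broken.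

Step 15
Reactants: 22 (2R,4aS,7R,8aS)-2-(4-bromo-2-chlorophenoxy)-7-[2-(tert-butyldimethylsilyloxy)propan-2-yl]-2,4a-dimethyldecahydronaphthalene
Product: 23 (2R,4aS,7R,8aS)-7-[2-(tert-butyldimethylsilyloxy)propan-2-yl]-2-[2-chloro-4-(prop-2-en-1-yl)phenoxy]-2,4a-dimethyldecahydronaphthalene
Conditions: allylSnBu3 (1.5 equiv), Pd(PPh3)4 (5 mol%), toluene, 100 °C
Reagents that add atoms: allyltributylstannane, C=CC[Sn](CCCC)(CCCC)CCCC
Why: Stille coupling; zerovalent palladium with triphenylphosphine inserts into the C–Br bond and leaves the C–Cl bond untouched.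

Step 16
Reactants: 24 allyl 4-bromophenyl ether
Product: 25 2-allyl-4-bromophenol
Conditions: N,N-diethylaniline, 200 °C
Reagents that add atoms: none
Why: Aromatic Claisen rearrangement ([3,3]-sigmatropic shift, then tautomerisation) delivers the allyl group to the ortho position.

Step 17
Reactants: 25 2-allyl-4-bromophenol
Product: 26 2-allyl-4-(4,4,5,5-tetramethyl-1,3,2-dioxaborolan-2-yl)phenol
Conditions: B2pin2 (1.2 equiv), Pd(dppf)Cl2 (3 mol%), KOAc (3 equiv), 1,4-dioxane, 90 °C
Reagents that add atoms: bis(pinacolato)diboron, CC1(C)OB(OC1(C)C)B1OC(C)(C)C(C)(C)O1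
Why: Miyaura borylation of the aryl bromide; acetate is too weak a base to start a Suzuki–Miyaura coupling or to disturb the free phenol.

Step 18
Reactants: 23 (2R,4aS,7R,8aS)-7-[2-(tert-butyldimethylsilyloxy)propan-2-yl]-2-[2-chloro-4-(prop-2-en-1-yl)phenoxy]-2,4a-dimethyldecahydronaphthalene; 26 2-allyl-4-(4,4,5,5-tetramethyl-1,3,2-dioxaborolan-2-yl)phenol
Product: 27 (2R,4aS,7R,8aS)-7-[2-(tert-butyldimethylsilyloxy)propan-2-yl]-2-{[4'-hydroxy-3',5-di(prop-2-en-1-yl)-[1,1'-biphenyl]-2-yl]oxy}-2,4a-dimethyldecahydronaphthalene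
Conditions: 26 (1.5 equiv), Pd(OAc)2 (5 mol%), XPhos (10 mol%), K3PO4 (3 equiv), 1,4-dioxane/H2O, 90 °C
Reagents that add atoms: none
Why: Suzuki–Miyaura coupling of the hindered ortho-alkoxy aryl chloride, made possible by the bulky electron-rich biarylphosphine on palladium; the phenol is carried through as its phenoxide.

Step 19
Reactants: 27 (2R,4aS,7R,8aS)-7-[2-(tert-butyldimethylsilyloxy)propan-2-yl]-2-{[4'-hydroxy-3',5-di(prop-2-en-1-yl)-[1,1'-biphenyl]-2-yl]oxy}-2,4a-dimethyldecahydronaphthalene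
Product: 28 (2R,4aS,7R,8aS)-2-{[4'-hydroxy-3',5-di(prop-2-en-1-yl)-[1,1'-biphenyl]-2-yl]oxy}-7-(2-hydroxypropan-2-yl)-2,4a-dimethyldecahydronaphthalene (CNP0342687.1)
Conditions: TBAF (5 equiv), THF, 65 °C
Reagents that add atoms: none
Why: Fluoride-mediated cleavage of the tertiary silyl ether, chosen because it is free of acid and so spares the acid-labile aryl tert-alkyl ether and the allyl groups.

Compound list
1 | (R)-2-methylglycidol | C[C@@]1(CO)CO1 | starting material
2 | (S)-2-methylpent-4-ene-1,2-diol | C[C@@](O)(CO)CC=C | intermediate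
3 | (S)-2-hydroxy-2-methylpent-4-en-1-yl 4-methylbenzenesulfonate | C[C@@](O)(COS(=O)(=O)c1ccc(C)cc1)CC=C | intermediate
4 | (S)-2-methyl-2-(prop-2-en-1-yl)oxirane | C[C@]1(CC=C)CO1 | intermediate
5 | (R)-5-methyloct-7-ene-1,5-diol | OCCCC[C@@](C)(O)CC=C | intermediate
6 | (R)-5-methyl-1,5-bis(triethylsilyloxy)oct-7-ene | CC[Si](CC)(CC)OCCCC[C@@](C)(O[Si](CC)(CC)CC)CC=C | intermediate
7 | 2-methylbut-3-yn-2-ol | CC(C)(O)C#C | starting material
8 | tert-butyldimethyl[(2-methylbut-3-yn-2-yl)oxy]silane | C#CC(C)(C)O[Si](C)(C)C(C)(C)C | intermediate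
9 | (5R,7E)-10-(tert-butyldimethylsilyloxy)-5,10-dimethyl-9-methylidene-1,5-bis(triethylsilyloxy)undec-7-ene | CC[Si](CC)(CC)OCCCC[C@@](C)(O[Si](CC)(CC)CC)C/C=C/C(=C)C(C)(C)O[Si](C)(C)C(C)(C)C | intermediate
10 | (5R,7E)-10-(tert-butyldimethylsilyloxy)-5,10-dimethyl-9-methylidene-5-(triethylsilyloxy)undec-7-enal | O=CCCC[C@@](C)(O[Si](CC)(CC)CC)C/C=C/C(=C)C(C)(C)O[Si](C)(C)C(C)(C)C | intermediate
11 | 2-[(dimethylamino)methyl] derivative of 10 (Mannich base, both C2 epimers) | O=CC(CN(C)C)CC[C@@](C)(O[Si](CC)(CC)CC)C/C=C/C(=C)C(C)(C)O[Si](C)(C)C(C)(C)C | intermediate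
12 | (5R,7E)-10-(tert-butyldimethylsilyloxy)-5,10-dimethyl-2,9-dimethylidene-5-(triethylsilyloxy)undec-7-enal | C=C(C=O)CC[C@@](C)(O[Si](CC)(CC)CC)C/C=C/C(=C)C(C)(C)O[Si](C)(C)C(C)(C)C | intermediate
13 | (2R,4aR,8aR)-7-[2-(tert-butyldimethylsilyloxy)propan-2-yl]-2-methyl-2-(triethylsilyloxy)-1,3,4,5,6,8a-hexahydronaphthalene-4a(2H)-carbaldehyde (trans-fused) | CC[Si](CC)(CC)O[C@]1(C)CC[C@]2(C=O)CCC(C(C)(C)O[Si](C)(C)C(C)(C)C)=C[C@H]2C1 | intermediate
14 | (E)-N-(tert-butyldimethylsilyl)hydrazone of 13 | CC[Si](CC)(CC)O[C@]1(C)CC[C@]2(/C=N/N[Si](C)(C)C(C)(C)C)CCC(C(C)(C)O[Si](C)(C)C(C)(C)C)=C[C@H]2C1 | intermediate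
15 | (2R,4aS,8aR)-7-[2-(tert-butyldimethylsilyloxy)propan-2-yl]-2,4a-dimethyl-2-(triethylsilyloxy)-1,2,3,4,4a,5,6,8a-octahydronaphthalene | CC[Si](CC)(CC)O[C@]1(C)CC[C@]2(C)CCC(C(C)(C)O[Si](C)(C)C(C)(C)C)=C[C@H]2C1 | intermediate
16 | (2R,4aS,8aR)-7-[2-(tert-butyldimethylsilyloxy)propan-2-yl]-2,4a-dimethyl-1,2,3,4,4a,5,6,8a-octahydronaphthalen-2-ol | O[C@]1(C)CC[C@]2(C)CCC(C(C)(C)O[Si](C)(C)C(C)(C)C)=C[C@H]2C1 | intermediate
17 | (2R,4aS,7R,8aS)-7-[2-(tert-butyldimethylsilyloxy)propan-2-yl]-2,4a-dimethyldecahydronaphthalen-2-ol | O[C@]1(C)CC[C@]2(C)CC[C@@H](C(C)(C)O[Si](C)(C)C(C)(C)C)C[C@H]2C1 | intermediate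
18 | 4-bromo-2-chloro-1-iodobenzene | Brc1ccc(I)c(Cl)c1 | starting material
19 | (4-bromo-2-chlorophenyl)(hydroxy)(tosyloxy)iodane | OI(OS(=O)(=O)c1ccc(C)cc1)c1ccc(Br)cc1Cl | intermediate
20 | (4-bromo-2-chlorophenyl)(2,4,6-trimethoxyphenyl)iodonium 4-methylbenzenesulfonate | COc1cc(OC)c([I+]c2ccc(Br)cc2Cl)c(OC)c1.Cc1ccc(cc1)S(=O)(=O)[O-] | intermediate
21 | sodium alkoxide of 17 | [Na+].[O-][C@]1(C)CC[C@]2(C)CC[C@@H](C(C)(C)O[Si](C)(C)C(C)(C)C)C[C@H]2C1 | intermediate
22 | (2R,4aS,7R,8aS)-2-(4-bromo-2-chlorophenoxy)-7-[2-(tert-butyldimethylsilyloxy)propan-2-yl]-2,4a-dimethyldecahydronaphthalene | Brc1ccc(O[C@]2(C)CC[C@]3(C)CC[C@@H](C(C)(C)O[Si](C)(C)C(C)(C)C)C[C@H]3C2)c(Cl)c1 | intermediate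
23 | (2R,4aS,7R,8aS)-7-[2-(tert-butyldimethylsilyloxy)propan-2-yl]-2-[2-chloro-4-(prop-2-en-1-yl)phenoxy]-2,4a-dimethyldecahydronaphthalene | C=CCc1ccc(O[C@]2(C)CC[C@]3(C)CC[C@@H](C(C)(C)O[Si](C)(C)C(C)(C)C)C[C@H]3C2)c(Cl)c1 | intermediate
24 | allyl 4-bromophenyl ether | C=CCOc1ccc(Br)cc1 | starting material
25 | 2-allyl-4-bromophenol | C=CCc1cc(Br)ccc1O | intermediate
26 | 2-allyl-4-(4,4,5,5-tetramethyl-1,3,2-dioxaborolan-2-yl)phenol | C=CCc1cc(B2OC(C)(C)C(C)(C)O2)ccc1O | intermediate
27 | (2R,4aS,7R,8aS)-7-[2-(tert-butyldimethylsilyloxy)propan-2-yl]-2-{[4'-hydroxy-3',5-di(prop-2-en-1-yl)-[1,1'-biphenyl]-2-yl]oxy}-2,4a-dimethyldecahydronaphthalene | C=CCc1ccc(O[C@]2(C)CC[C@]3(C)CC[C@@H](C(C)(C)O[Si](C)(C)C(C)(C)C)C[C@H]3C2)c(-c2ccc(O)c(CC=C)c2)c1 | intermediate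
28 | (2R,4aS,7R,8aS)-2-{[4'-hydroxy-3',5-di(prop-2-en-1-yl)-[1,1'-biphenyl]-2-yl]oxy}-7-(2-hydroxypropan-2-yl)-2,4a-dimethyldecahydronaphthalene (CNP0342687.1) | C=CCc1ccc(O[C@]2(C)CC[C@]3(C)CC[C@@H](C(C)(C)O)C[C@H]3C2)c(-c2ccc(O)c(CC=C)c2)c1 | target

Total step count: 19 (15 in the main line; side branches are steps 5, 13, 16 and 17).
Longest linear sequence: 15 steps from 1 (steps 1–4, 6–12, 14, 15, 18, 19).

Steps most likely to fail

Step 9. The aluminium Lewis acid may ionise the tertiary dienylic silyl ether before cycloaddition, and the energy gap between the two chair arrangements of the tether, or between endo and exo formyl, may be too small, which would erode facial or ring-fusion selectivity. The fallback moves the cycloaddition to the ester oxidation level, where it can be run thermally without any Lewis acid. It sets out from 12: Pinnick oxidation (NaClO2, NaH2PO4, 2-methylbut-2-ene, t-BuOH/H2O) should give the trienoic acid F1, and Me3SiCHN2 in MeOH/toluene the methyl trienoate F2. Heating F2 (toluene, BHT, 170 °C, sealed tube) should give the trans-fused ester cycloadduct F3 through the same chair tether. Reduction with i-Bu2AlH (CH2Cl2, −78 °C) should give the angular primary alcohol F4, and Dess–Martin oxidation returns to the route at 13.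

Step 14. The hindered alkoxide may act as a base and remove the proton ortho to iodine (aryne pathway, regioisomeric ethers), or ligand coupling at the axial tertiary oxygen may be too slow and let the iodonium salt decompose. The fallback replaces the iodonium salt by nucleophilic aromatic substitution on a nitro-activated fluoroarene. It sets out from 17: KHMDS (THF, 0 °C) should give the potassium alkoxide F5, which with 4-bromo-1-fluoro-2-nitrobenzene should give the 4-bromo-2-nitrophenyl ether F6. Stille coupling with allylSnBu3 and Pd(PPh3)4 should give the 4-allyl-2-nitrophenyl ether F7, and Zn/NH4Cl (EtOH/H2O) the 2-amino-4-allylphenyl ether F8. Non-aqueous diazotisation–iodination (t-BuONO, CH2I2, MeCN) should give the 4-allyl-2-iodophenyl ether F9, and Suzuki–Miyaura coupling of F9 with 26 (Pd(PPh3)4, K3PO4, 1,4-dioxane/H2O) returns to the route at 27.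

Step 6. Turnover may be sluggish with the hindered propargylic ether, and equilibration of the new disubstituted alkene may stay incomplete, leaving (Z)-diene that cannot cyclise to the trans-decalin. The fallback builds the diene by a stereoretentive cross-coupling. It sets out from 6: cross-metathesis with vinylboronic acid pinacol ester (second-generation Grubbs catalyst, CH2Cl2, 40 °C) should give the (E)-alkenylboronate F10. In parallel, 3-hydroxy-3-methylbutan-2-one is silylated (TBSOTf, 2,6-lutidine) to the silyloxy ketone F11, deprotonated on its only enolisable side (KHMDS, THF, −78 °C) to the potassium enolate F12, and trapped with PhNTf2 as the enol triflate F13. Suzuki–Miyaura coupling of F10 with F13 (Pd(PPh3)4, K3PO4, THF/H2O) returns to the route at 9.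

Further compounds
F1 | step 9 | (5R,7E)-10-(tert-butyldimethylsilyloxy)-5,10-dimethyl-2,9-dimethylidene-5-(triethylsilyloxy)undec-7-enoic acid | C=C(C(=O)O)CC[C@@](C)(O[Si](CC)(CC)CC)C/C=C/C(=C)C(C)(C)O[Si](C)(C)C(C)(C)C
F2 | step 9 | methyl (5R,7E)-10-(tert-butyldimethylsilyloxy)-5,10-dimethyl-2,9-dimethylidene-5-(triethylsilyloxy)undec-7-enoate | C=C(C(=O)OC)CC[C@@](C)(O[Si](CC)(CC)CC)C/C=C/C(=C)C(C)(C)O[Si](C)(C)C(C)(C)C
F3 | step 9 | methyl (2R,4aR,8aR)-7-[2-(tert-butyldimethylsilyloxy)propan-2-yl]-2-methyl-2-(triethylsilyloxy)-1,3,4,5,6,8a-hexahydronaphthalene-4a(2H)-carboxylate | CC[Si](CC)(CC)O[C@]1(C)CC[C@]2(C(=O)OC)CCC(C(C)(C)O[Si](C)(C)C(C)(C)C)=C[C@H]2C1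
F4 | step 9 | [(2R,4aR,8aR)-7-[2-(tert-butyldimethylsilyloxy)propan-2-yl]-2-methyl-2-(triethylsilyloxy)-1,3,4,5,6,8a-hexahydronaphthalen-4a(2H)-yl]methanol | CC[Si](CC)(CC)O[C@]1(C)CC[C@]2(CO)CCC(C(C)(C)O[Si](C)(C)C(C)(C)C)=C[C@H]2C1
F5 | step 14 | potassium alkoxide of 17 | [K+].[O-][C@]1(C)CC[C@]2(C)CC[C@@H](C(C)(C)O[Si](C)(C)C(C)(C)C)C[C@H]2C1
F6 | step 14 | (2R,4aS,7R,8aS)-2-(4-bromo-2-nitrophenoxy)-7-[2-(tert-butyldimethylsilyloxy)propan-2-yl]-2,4a-dimethyldecahydronaphthalene | Brc1ccc(O[C@]2(C)CC[C@]3(C)CC[C@@H](C(C)(C)O[Si](C)(C)C(C)(C)C)C[C@H]3C2)c([N+](=O)[O-])c1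
F7 | step 14 | (2R,4aS,7R,8aS)-7-[2-(tert-butyldimethylsilyloxy)propan-2-yl]-2,4a-dimethyl-2-[2-nitro-4-(prop-2-en-1-yl)phenoxy]decahydronaphthalene | C=CCc1ccc(O[C@]2(C)CC[C@]3(C)CC[C@@H](C(C)(C)O[Si](C)(C)C(C)(C)C)C[C@H]3C2)c([N+](=O)[O-])c1
F8 | step 14 | 2-{[(2R,4aS,7R,8aS)-7-[2-(tert-butyldimethylsilyloxy)propan-2-yl]-2,4a-dimethyldecahydronaphthalen-2-yl]oxy}-5-(prop-2-en-1-yl)aniline | C=CCc1ccc(O[C@]2(C)CC[C@]3(C)CC[C@@H](C(C)(C)O[Si](C)(C)C(C)(C)C)C[C@H]3C2)c(N)c1
F9 | step 14 | (2R,4aS,7R,8aS)-7-[2-(tert-butyldimethylsilyloxy)propan-2-yl]-2-[2-iodo-4-(prop-2-en-1-yl)phenoxy]-2,4a-dimethyldecahydronaphthalene | C=CCc1ccc(O[C@]2(C)CC[C@]3(C)CC[C@@H](C(C)(C)O[Si](C)(C)C(C)(C)C)C[C@H]3C2)c(I)c1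
F10 | step 6 | 2-[(1E,4R)-4-methyl-4,8-bis(triethylsilyloxy)oct-1-en-1-yl]-4,4,5,5-tetramethyl-1,3,2-dioxaborolane | CC[Si](CC)(CC)OCCCC[C@@](C)(O[Si](CC)(CC)CC)C/C=C/B1OC(C)(C)C(C)(C)O1
F11 | step 6 | 3-(tert-butyldimethylsilyloxy)-3-methylbutan-2-one | CC(=O)C(C)(C)O[Si](C)(C)C(C)(C)C
F12 | step 6 | potassium 3-(tert-butyldimethylsilyloxy)-3-methylbut-1-en-2-olate | [K+].[O-]C(=C)C(C)(C)O[Si](C)(C)C(C)(C)C
F13 | step 6 | 3-(tert-butyldimethylsilyloxy)-3-methylbut-1-en-2-yl trifluoromethanesulfonate | C=C(OS(=O)(=O)C(F)(F)F)C(C)(C)O[Si](C)(C)C(C)(C)C
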